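## Retrosynthetic overview
1. The target comes from the tetra-O-benzyl (2S)-flavanone by a final global hydrogenolysis. C-2 is secured on that protected flavanone by a catalytic kinetic resolution (asymmetric transfer hydrogenation).
2. Flavanone ring C comes from oxa-Michael closure of a 2'-hydroxychalcone. The chalcone Cα=Cβ bond comes from a Claisen–Schmidt aldol condensation of a ring A acetophenone with a 4-(flavon-3-yloxy)benzaldehyde, which is the fragment union.
3. The aldehyde comes from SNAr of 5,7,4'-tri-O-benzylkaempferol (free 3-OH) on 4-fluorobenzaldehyde.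
4. Tri-O-benzylkaempferol comes from DMDO C-3 hydroxylation of tri-O-benzylapigenin. That flavone comes from I2/DMSO cyclisation of a chalcone made from dibenzylphloroacetophenone and 4-(benzyloxy)benzaldehyde.
5. Ring order: flavone pyranone first, C3–O–aryl ether second, flavanone pyranone last. Both ring A units come from 2,4,6-trihydroxyacetophenone.

Assumption: the single stereocentre written [C@H] is C-2 of the flavanone unit and is (S); DMDO is used as a separately prepared acetone stock solution.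

## Route

Step 1
Reactants: 1 2,4,6-trihydroxyacetophenone
Product: 2 1-[2,4-bis(benzyloxy)-6-hydroxyphenyl]ethan-1-one
Conditions: BnBr (2.1 equiv), K2CO3 (2.2 equiv), DMF, 25 to 60 °C
Reagents that add atoms: benzyl bromide, BrCc1ccccc1
Why: Williamson ether synthesis, in which the last ortho OH stays hydrogen-bonded to the acetyl carbonyl and is the least reactive, so two equivalents of BnBr stop at the 2,4-dibenzyl ether.

Step 2
Reactants: 2 1-[2,4-bis(benzyloxy)-6-hydroxyphenyl]ethan-1-one; 3 4-(benzyloxy)benzaldehyde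
Product: 5 (E)-1-[2,4-bis(benzyloxy)-6-hydroxyphenyl]-3-[4-(benzyloxy)phenyl]prop-2-en-1-one, via racemic aldol adduct 4 (not isolated)
Conditions: KOH (50% aq), EtOH, rt, 36 h; then 1 M HCl
Reagents that add atoms: none
Why: Claisen–Schmidt aldol condensation, in which the methyl ketone enolate adds to the non-enolisable aldehyde and E1cB loss of water gives the thermodynamically favoured (E)-chalcone.

Step 3
Reactants: 5 (E)-1-[2,4-bis(benzyloxy)-6-hydroxyphenyl]-3-[4-(benzyloxy)phenyl]prop-2-en-1-one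
Product: 7 5,7-bis(benzyloxy)-2-[4-(benzyloxy)phenyl]-4H-chromen-4-one, via racemic tribenzyl flavanone 6 (not isolated)
Conditions: I2 (5 mol %), DMSO, 130 °C, 2 h
Reagents that add atoms: none
Why: I2/DMSO oxidative cyclisation, in which oxa-Michael closure, α-iodination and loss of HI give the pyranone while DMSO re-oxidises HI, and the low I2 loading and short time spare the 5-O-benzyl ether.

Step 4
Reactants: 7 5,7-bis(benzyloxy)-2-[4-(benzyloxy)phenyl]-4H-chromen-4-one
Product: 9 5,7-bis(benzyloxy)-2-[4-(benzyloxy)phenyl]-3-hydroxy-4H-chromen-4-one, via racemic flavone 2,3-epoxide 8 (not isolated)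
Conditions: DMDO (acetone solution, 3 equiv), CH2Cl2, 0 °C; then p-TsOH (cat.), rt
Reagents that add atoms: dimethyldioxirane, CC1(C)OO1
Why: Dioxirane epoxidation of the enol-ether-like C2=C3 bond, followed by acid-catalysed epoxide opening and loss of H-3, gives the flavonol, and the benzyl ethers are inert at 0 °C.

Step 5
Reactants: 9 5,7-bis(benzyloxy)-2-[4-(benzyloxy)phenyl]-3-hydroxy-4H-chromen-4-one; 10 4-fluorobenzaldehyde
Product: 11 4-({5,7-bis(benzyloxy)-2-[4-(benzyloxy)phenyl]-4-oxo-4H-chromen-3-yl}oxy)benzaldehyde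
Conditions: K2CO3 (2 equiv), 10 (1.5 equiv), degassed DMF, 110 °C, Ar, 12 h
Reagents that add atoms: none
Why: Nucleophilic aromatic substitution (addition–elimination), in which the only free OH gives an oxyanion that displaces fluoride para to the activating formyl group, and argon prevents oxygenolysis of the flavonolate.

Step 6
Reactants: 1 2,4,6-trihydroxyacetophenone
Product: 12 1-(2,6-dihydroxy-4-methoxyphenyl)ethan-1-one
Conditions: Me2SO4 (1.0 equiv), K2CO3 (1.05 equiv), acetone, reflux, 4 h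
Reagents that add atoms: dimethyl sulfate, COS(=O)(=O)OC
Why: Selective Williamson O-methylation, because the para OH is the most acidic and the only one not chelated to the carbonyl, so one equivalent of Me2SO4 reacts there first.

Step 7
Reactants: 12 1-(2,6-dihydroxy-4-methoxyphenyl)ethan-1-one
Product: 13 1-[2-(benzyloxy)-6-hydroxy-4-methoxyphenyl]ethan-1-one
Conditions: BnBr (1.05 equiv), K2CO3 (1.1 equiv), acetone, reflux
Reagents that add atoms: benzyl bromide, BrCc1ccccc1
Why: Williamson mono-benzylation of two equivalent OH groups, in which the remaining OH becomes firmly chelated to the carbonyl after the first alkylation and does not react further.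

Step 8
Reactants: 13 1-[2-(benzyloxy)-6-hydroxy-4-methoxyphenyl]ethan-1-one; 11 4-({5,7-bis(benzyloxy)-2-[4-(benzyloxy)phenyl]-4-oxo-4H-chromen-3-yl}oxy)benzaldehyde
Product: 15 (E)-1-[2-(benzyloxy)-6-hydroxy-4-methoxyphenyl]-3-[4-({5,7-bis(benzyloxy)-2-[4-(benzyloxy)phenyl]-4-oxo-4H-chromen-3-yl}oxy)phenyl]prop-2-en-1-one, via racemic beta-hydroxy ketone 14 (not isolated)
Conditions: KOH (50% aq, 10 equiv), EtOH/THF 1:1, 0 °C to rt, 36 h; then cold 1 M HCl to pH 5
Reagents that add atoms: none
Why: Intermolecular Claisen–Schmidt aldol condensation that joins the two halves, since the aldehyde is by far the most electrophilic carbonyl, the electron-rich fully substituted flavone tolerates hydroxide at room temperature, and E1cB dehydration gives the (E)-chalcone.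

Step 9
Reactants: 15 (E)-chalcone from step 8
Product: 16 racemic 5-(benzyloxy)-2-[4-({5,7-bis(benzyloxy)-2-[4-(benzyloxy)phenyl]-4-oxo-4H-chromen-3-yl}oxy)phenyl]-7-methoxychroman-4-one
Conditions: NaOAc (10 equiv), EtOH/THF, reflux, 36 h; recovered 15 is resubmitted
Reagents that add atoms: none
Why: Intramolecular oxa-Michael addition (chalcone–flavanone isomerisation), in which the 6'-benzyloxy group twists the enone out of conjugation so the equilibrium favours the flavanone, and C-2 is formed racemic here and resolved in step 10.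

Step 10
Reactants: 16 racemic tetra-O-benzyl flavanone
Product: 17 (2S)-5-(benzyloxy)-2-[4-({5,7-bis(benzyloxy)-2-[4-(benzyloxy)phenyl]-4-oxo-4H-chromen-3-yl}oxy)phenyl]-7-methoxychroman-4-one
Conditions: Cp*RhCl[(R,R)-TsDPEN] (1–2 mol %), HCO2H/Et3N 5:2, EtOAc, 40 °C, stopped at 52–55% conversion (chiral HPLC); SiO2 chromatography
Reagents that add atoms: none
Why: Noyori–Ikariya asymmetric transfer hydrogenation run as a kinetic resolution, in which the (R,R)-catalyst forms (4R)-alcohols and finds its preferred carbonyl face anti to the C-2 aryl only in the (2R)-ketone, so that ketone goes to the easily separated cis-(2R,4R)-flavan-4-ol while the (2S)-ketone remains in at least 98% ee and the vinylogous-ester flavone carbonyl is untouched.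

Step 11
Reactants: 17 (2S)-tetra-O-benzyl flavanone
Product: 18 (2S)-2-(4-{[5,7-dihydroxy-2-(4-hydroxyphenyl)-4-oxo-4H-chromen-3-yl]oxy}phenyl)-5-hydroxy-7-methoxychroman-4-one (CNP0173006.1)
Conditions: H2 (1 atm), 10% Pd/C, THF/MeOH 1:1, rt, monitored by TLC
Reagents that add atoms: none
Why: Catalytic hydrogenolysis removes all four O-benzyl groups under neutral conditions, which cannot trigger the base-induced retro-oxa-Michael opening that would racemise C-2, and it leaves the tetrasubstituted flavone C2=C3 bond, both carbonyls and the C3–O–aryl ether intact.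

## Compound list
1 | 2,4,6-trihydroxyacetophenone | CC(=O)c1c(O)cc(O)cc1O | starting material
2 | 1-[2,4-bis(benzyloxy)-6-hydroxyphenyl]ethan-1-one | CC(=O)c1c(O)cc(OCc2ccccc2)cc1OCc1ccccc1 | intermediate
3 | 4-(benzyloxy)benzaldehyde | O=Cc1ccc(OCc2ccccc2)cc1 | starting material
4 | racemic 1-[2,4-bis(benzyloxy)-6-hydroxyphenyl]-3-[4-(benzyloxy)phenyl]-3-hydroxypropan-1-one (not isolated) | O=C(CC(O)c1ccc(OCc2ccccc2)cc1)c1c(O)cc(OCc2ccccc2)cc1OCc1ccccc1 | intermediate
5 | (E)-1-[2,4-bis(benzyloxy)-6-hydroxyphenyl]-3-[4-(benzyloxy)phenyl]prop-2-en-1-one | O=C(/C=C/c1ccc(OCc2ccccc2)cc1)c1c(O)cc(OCc2ccccc2)cc1OCc1ccccc1 | intermediate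
6 | racemic 5,7-bis(benzyloxy)-2-[4-(benzyloxy)phenyl]chroman-4-one (not isolated) | O=C1CC(c2ccc(OCc3ccccc3)cc2)Oc2cc(OCc3ccccc3)cc(OCc3ccccc3)c21 | intermediate
7 | 5,7-bis(benzyloxy)-2-[4-(benzyloxy)phenyl]-4H-chromen-4-one (tri-O-benzylapigenin) | O=c1cc(-c2ccc(OCc3ccccc3)cc2)oc2cc(OCc3ccccc3)cc(OCc3ccccc3)c12 | intermediate
8 | racemic 2,3-epoxide of 7 (not isolated) | O=C1C2OC2(c2ccc(OCc3ccccc3)cc2)Oc2cc(OCc3ccccc3)cc(OCc3ccccc3)c21 | intermediate
9 | 5,7-bis(benzyloxy)-2-[4-(benzyloxy)phenyl]-3-hydroxy-4H-chromen-4-one (5,7,4'-tri-O-benzylkaempferol) | O=c1c(O)c(-c2ccc(OCc3ccccc3)cc2)oc2cc(OCc3ccccc3)cc(OCc3ccccc3)c12 | intermediate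
10 | 4-fluorobenzaldehyde | O=Cc1ccc(F)cc1 | starting material
11 | 4-({5,7-bis(benzyloxy)-2-[4-(benzyloxy)phenyl]-4-oxo-4H-chromen-3-yl}oxy)benzaldehyde | O=Cc1ccc(Oc2c(-c3ccc(OCc4ccccc4)cc3)oc3cc(OCc4ccccc4)cc(OCc4ccccc4)c3c2=O)cc1 | intermediate
12 | 1-(2,6-dihydroxy-4-methoxyphenyl)ethan-1-one | COc1cc(O)c(C(C)=O)c(O)c1 | intermediate
13 | 1-[2-(benzyloxy)-6-hydroxy-4-methoxyphenyl]ethan-1-one | COc1cc(O)c(C(C)=O)c(OCc2ccccc2)c1 | intermediate
14 | racemic 1-[2-(benzyloxy)-6-hydroxy-4-methoxyphenyl]-3-hydroxy-3-[4-({5,7-bis(benzyloxy)-2-[4-(benzyloxy)phenyl]-4-oxo-4H-chromen-3-yl}oxy)phenyl]propan-1-one (not isolated) | COc1cc(O)c(C(=O)CC(O)c2ccc(Oc3c(-c4ccc(OCc5ccccc5)cc4)oc4cc(OCc5ccccc5)cc(OCc5ccccc5)c4c3=O)cc2)c(OCc2ccccc2)c1 | intermediate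
15 | (E)-1-[2-(benzyloxy)-6-hydroxy-4-methoxyphenyl]-3-[4-({5,7-bis(benzyloxy)-2-[4-(benzyloxy)phenyl]-4-oxo-4H-chromen-3-yl}oxy)phenyl]prop-2-en-1-one | COc1cc(O)c(C(=O)/C=C/c2ccc(Oc3c(-c4ccc(OCc5ccccc5)cc4)oc4cc(OCc5ccccc5)cc(OCc5ccccc5)c4c3=O)cc2)c(OCc2ccccc2)c1 | intermediate
16 | racemic 5-(benzyloxy)-2-[4-({5,7-bis(benzyloxy)-2-[4-(benzyloxy)phenyl]-4-oxo-4H-chromen-3-yl}oxy)phenyl]-7-methoxychroman-4-one | COc1cc(OCc2ccccc2)c2c(c1)OC(c1ccc(Oc3c(-c4ccc(OCc5ccccc5)cc4)oc4cc(OCc5ccccc5)cc(OCc5ccccc5)c4c3=O)cc1)CC2=O | intermediate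
17 | (2S)-5-(benzyloxy)-2-[4-({5,7-bis(benzyloxy)-2-[4-(benzyloxy)phenyl]-4-oxo-4H-chromen-3-yl}oxy)phenyl]-7-methoxychroman-4-one | COc1cc(OCc2ccccc2)c2c(c1)O[C@H](c1ccc(Oc3c(-c4ccc(OCc5ccccc5)cc4)oc4cc(OCc5ccccc5)cc(OCc5ccccc5)c4c3=O)cc1)CC2=O | intermediate
18 | (2S)-2-(4-{[5,7-dihydroxy-2-(4-hydroxyphenyl)-4-oxo-4H-chromen-3-yl]oxy}phenyl)-5-hydroxy-7-methoxychroman-4-one (CNP0173006.1) | COc1cc(O)c2c(c1)O[C@H](c1ccc(Oc3c(-c4ccc(O)cc4)oc4cc(O)cc(O)c4c3=O)cc1)CC2=O | target

## Step count and risks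
Total step count: 11.
Longest linear sequence: 9 steps (1 → 2 → 5 → 7 → 9 → 11 → 15 → 16 → 17 → 18, that is steps 1–5 and 8–11).

**Step 5 (SNAr O-arylation).**
- Risk: the flavonolate is flanked by the 2-aryl group and the C-4 carbonyl and is only a modest nucleophile. It also degrades at 110 °C if traces of oxygen are present.
- Fallback: it sets out from 9 and comes back at 11, replacing addition–elimination by metal-free arylation with a diaryliodonium salt.
- 4-Formylphenylboronic acid, PhI(OAc)2 and BF3·OEt2 (CH2Cl2, 0 °C, then aqueous NaBF4) give (4-formylphenyl)(phenyl)iodonium tetrafluoroborate F1.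
- Compound 9 is deprotonated with t-BuOK in THF at 0 °C and arylated by the salt at room temperature through ligand coupling at trivalent iodine. The electron-poorer formylphenyl group is the one transferred, which gives 11.

**Step 8 (Claisen–Schmidt union).**
- Risk: prolonged contact with hydroxide could open the pyranone of 11, and the large aldehyde is poorly soluble in ethanol.
- Fallback: it sets out from 13 (with 11) and comes back at 16. It stays within aldol chemistry but uses a Lewis-acid Mukaiyama addition instead of a hydroxide condensation.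
- Compound 13 is bis-silylated with TMSOTf/Et3N (CH2Cl2, 0 °C) to {1-[2-(benzyloxy)-4-methoxy-6-(trimethylsilyloxy)phenyl]ethenyloxy}trimethylsilane F2.
- This silyl enol ether adds to 11 with BF3·OEt2 (3 equiv) in CH2Cl2 at −78 °C. Work-up with 1 M HCl/THF removes the silyl groups and gives the beta-hydroxy ketone 14, now isolated.
- Heating 14 with NaOAc in EtOH causes E1cB dehydration and oxa-Michael closure in one operation, giving 16.

**Step 10 (kinetic resolution).**
- Risk: the 5-benzyloxy, electron-rich ketone may be reduced slowly or with too low a selectivity factor on this large substrate.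
- Fallback: it sets out from 16 and comes back at 17. The chemical resolution is replaced by preparative chromatography on an amylose tris(3,5-dimethylphenylcarbamate) chiral stationary phase (hexane/i-PrOH/CH2Cl2).
- The first-choice fraction is 17. The antipode, (2R)-5-(benzyloxy)-2-[4-({5,7-bis(benzyloxy)-2-[4-(benzyloxy)phenyl]-4-oxo-4H-chromen-3-yl}oxy)phenyl]-7-methoxychroman-4-one F3, is collected and re-equilibrated to 16 with NaOAc in refluxing EtOH (through 15) for recycling.

## Further compounds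
F1 | step 5 | (4-formylphenyl)(phenyl)iodonium tetrafluoroborate | O=Cc1ccc([I+]c2ccccc2)cc1.F[B-](F)(F)F
F2 | step 8 | {1-[2-(benzyloxy)-4-methoxy-6-(trimethylsilyloxy)phenyl]ethenyloxy}trimethylsilane | C=C(O[Si](C)(C)C)c1c(O[Si](C)(C)C)cc(OC)cc1OCc1ccccc1
F3 | step 10 | (2R)-5-(benzyloxy)-2-[4-({5,7-bis(benzyloxy)-2-[4-(benzyloxy)phenyl]-4-oxo-4H-chromen-3-yl}oxy)phenyl]-7-methoxychroman-4-one | COc1cc(OCc2ccccc2)c2c(c1)O[C@@H](c1ccc(Oc3c(-c4ccc(OCc5ccccc5)cc4)oc4cc(OCc5ccccc5)cc(OCc5ccccc5)c4c3=O)cc1)CC2=O
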